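The vessel is a closed, stirred flask with two phases: salt and spent salt sit in the second, the other species in the first, and the carrier passes between its spent and fresh forms as substrate becomes target.

substrate 0.80 M; salt in the second phase 0.760 M; spent carrier 80 mM; time 10 s; volume of the second phase over the first 0.50

    target + fresh carrier ⇌ isomer of the product + fresh carrier, rate k1*[target]*[fresh carrier] forward; the back reaction follows from the equilibrium constant (K1 = 0.12, k1 = 0.17 L mol⁻¹ s⁻¹)
    crystals ⇌ target, rate k2*(cs2 - [target]) while solid is left; crystals form when [target] > cs2 (cs2 = 0.45 M, k2 = 4.0 s⁻¹)
    spent carrier + salt in the second phase ⇌ fresh carrier + spent salt in the second phase (K3 = 2.1, k3 = 0.59 L mol⁻¹ s⁻¹)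
    substrate + fresh carrier → target + spent carrier (k4 = 0.53 L mol⁻¹ s⁻¹)

- amounts and yields of target count crystals too
- in the second phase: salt in the second phase, spent salt in the second phase; everything else is in the first
- charges count per volume of the first phase; a concentration in a rate is the amount of a species over the volume of its own phase; every rate counts per litre of the first phase
- given per volume of solution although it is solid: crystals
- run time (flask): 10 s

- dawn: doubling the amount of salt in the second phase, all else as stated
- summer: doubling the solubility in step 2, all else as stated
- autumn: doubling the dissolution coefficient of step 2, all else as stated

- target and crystals together at 10 s, in percent of the substrate charged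
- concentration of target in solution at 1.0 s, in percent of saturation
- the change that raises the amount of target and crystals together at 10 s, in percent of the substrate charged most ("none" if none brings more than 2 percentage points) (dawn / summer / autumn / none)
- amount of target and crystals together at 10 s, in percent of the substrate charged, after dawn

I follow the carrier. Per unit of carrier, salt (at 1.52 M in its own phase) renews spent carrier at 0.897 s⁻¹, and substrate uses fresh carrier at 0.424 s⁻¹. I call the fresh share the making rate over the sum of making, using and the back run of step 3; at the charge it is 67.9%. So c(target) opens at 0.0230 M s⁻¹, and that rate, held, gives a first answer of 0.230 M in 10 s, or 28.8% of the substrate.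

That looks at odds with the half-lives, 0.77 s for spent carrier by step 3 and 1.6 s for fresh carrier by step 4, both far shorter than the run, and with the 95.0% the charges allow. Counting turns clears it up: one turn of the carrier charge moves 10.0% of the substrate and, at the opening rates, lasts 3.47 s, so the run holds about 2.88 turns.

Now I put the first answer back and go round again. By that answer salt has lost 0.285 M, now spent salt feeding the back run, so with 0.570 M substrate the share falls to 54.8% and the rate to 0.0132 M s⁻¹. The mean rate, over the run less a lag of 0.757 s, gives 0.168 M, or 21.0% converted. That is less than the solubility, so I expect no crystals by 10 s, and summer and autumn have nothing to act on in that time. For dawn I reckon the same way: the share opens at 80.9%, the first answer is 0.274 M with 0.339 M salt lost, the share falls to 74.8%, and the second round gives 0.211 M, or 26.3% converted.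

The forecast gives 21.8% of target, 2.2% of saturation, dawn as the best change and 26.3% of target after it: “so no crystals form and summer and autumn change nothing”. The flask gives 20.9% at 10 s and 2.21% of saturation at 1.0 s. Dawn adds 5 percentage points, reaching 25.9%, while summer and autumn add 0 points and 0 points. In this flask at 10.0 s, substrate gone is 21.6% of the charge, and isomer holds 0.697% of the charge.

Fresh carrier is the reading to watch. In this flask the share reckoned from the substrate and salt left at 10.0 s is 58.3%, and 58.9% of the carrier charge stood as fresh carrier. In the flask left until 25 s, substrate 55.6% and salt 48.1% of its charge give making 0.431 s⁻¹, using 0.236 s⁻¹ and back run 0.222 s⁻¹. Its share is 48.5%, below the opening 67.9%; fresh carrier stood at 49.2% of the carrier charge, and target and crystals together at 41.7% of the substrate charged.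

The numbers of this flask are assumed; no experiment stands behind them.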